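The readings were generated by integration with made-up constants.

The eta run is slow: 12.8% of its free monomer still stands after 8.00 h.

| flask | free monomer | protic impurity | initiator | remark | time |
|---|---|---|---|---|---|
| eta | 10 mM | 10 mM | 1 mM | run made earlier |  |
| delta | 40 mM | 10 mM | 1 mM | run made earlier |  |
| flask | 20 mM | 10.0 mM | 1.0 mM |  | 40 h |

- eta (time / h: monomer in chains / %, free monomer / %): 3.00: 34.1, 41.4; 8.00: 51.2, 12.8; 15.0: 55.2, 2.5; 40.0: 54.0, 0
- delta (time / h: monomer in chains / %, free monomer / %): 3.00: 31.7, 50.3; 8.00: 52.6, 24.3; 15.0: 60.3, 14.2; 40.0: 65.4, 8.5

(standard deviation of a reading: 0.5 percentage points)

- whether the average number of monomer units in a chain (chains begun, living or dead) reaches 4.0 by 40 h (yes / no)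
- average number of monomer units in a chain (chains begun, living or dead) at 40 h

- the average divides the monomer in chains by the number of chains begun, living and dead together
- the earlier runs do not show the number of chains; that part of a forecast is a guess

Monomer that is neither free nor in chains is missing, and I take it as lost to protic impurity. I assume both losses are first order in c(free monomer), so their ratio does not contain it. At 3.00 h that ratio reads 1.39 in the eta run and 1.76 in the delta run. The flask's charge lies between theirs, so I take the mean, 1.58. This is the split, monomer in chains over monomer missing, a selectivity factor.

By 40 h the flask should hold about 12.2 mM in chains. If chains begun equal c(initiator), a guess, the length is 12.2. I read the split at these charges of protic impurity and initiator, so leave them alone.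

The forecast says yes and 12, with the caution “Chain count is the guess”.

The flask gives yes and 11.7.

    free monomer + initiator → living end + monomer in chains (k = 330 /M/h)
    free monomer + living end → monomer in chains + living end, rate k2*[living end]*[free monomer] (k = 150 /M/h)
    protic impurity + free monomer → quenched substrate (k = 14.0 /M/h)
    living end + monomer in chains → dead end (k = 4.20 /M/h)

In the flask, free monomer goes into chains at 1.8 times its rate into quenched substrate at 3.20 h, but at 0.68 times at 40.0 h. At 40.0 h the flask's split, monomer in chains over monomer missing, comes to 1.43. In the eta run, its own split of 1.39 puts 58.2% of the charge in chains, and the reading at 40.0 h is 54.0%.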